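**Retrosynthetic overview**
- Target ⇒ MOM removal, benzylic alcohol oxidation and two directed ortho-metalations (isovaleryl and formyl carbons) ⇒ a C4-benzylated guai-5-en-11-ol carrying a bare tris(MOM)phloroglucinol ring.
- Key step: the C4 quaternary centre and the C5=C6 alkene come from an Ireland–Claisen rearrangement of the C6β arylacetate of a guai-4-en-6-ol (chirality transfer O-6 → C-4). The carboxyl is then removed by hydrodecarboxylation (traceless tether). This replaces the usual o-quinone methide/terpene alkene union.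
- Guai-4-ene-6β,11-diol ⇒ enone ⇒ oxidative 1,3-transposition of guai-5-ene-4,11-diol ⇒ epoxide/cyclopropylcarbinyl opening of (−)-α-gurjunene, which supplies C1, C7 and C10.
- Arylacetic acid ⇒ phloroglucinol (MOM protection, lithiation/oxirane, oxidation).
- Ring order: the fused five- and seven-membered carbocycles are bought in the terpene (cyclopropane opened in step 2); the aromatic ring is bought and fully substituted last.

Assumption: (−)-α-gurjunene, phloroglucinol and 3-methylbutanal are bought; guaiane numbering is used (five-membered ring C1–C5, seven-membered ring C1, C5–C10, C11 carbinol carbon, C15 methyl on C4); β is the face of H-1 and of the C7 side chain.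

**Step 1**
Reactants: 1 (−)-α-gurjunene
Product: 2 4α,5α-epoxy-α-gurjunene (epoxide on the face opposite the cyclopropane)
Conditions: dimethyldioxirane (1.1 equiv, 0.07 M in acetone), −20 → 0 °C
Reagents that add atoms: dimethyldioxirane, CC1(C)OO1
Why: Concerted dioxirane epoxidation of the electron-rich tetrasubstituted C4=C5 alkene under neutral conditions (the product is an acid-labile cyclopropylcarbinyl epoxide), expected anti to the cyclopropane; the face is immaterial because C4 and C5 become sp2 again by step 3.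

**Step 2**
Reactants: 2 4α,5α-epoxy-α-gurjunene
Product: 3 (1R,4R,7R,10R)-guai-5-ene-4,11-diol
Conditions: HClO4 (1 mol %), THF/H2O (1:1), 0 °C
Reagents that add atoms: water, O
Why: Acid-catalysed epoxide ionisation at C5 gives a cyclopropylcarbinyl cation that opens by cyclopropylcarbinyl–homoallyl rearrangement (C6–C11 cleavage, new C5=C6 alkene) and water captures the tertiary C11 cation, the same reaction type as the hydration of 2-carene oxide to p-menth-2-ene-1,8-diol; C1, C7 and C10 are not involved.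

**Step 3**
Reactants: 3 (1R,4R,7R,10R)-guai-5-ene-4,11-diol
Product: 4 (1R,7S,10R)-11-hydroxyguai-4-en-6-one
Conditions: [C5H5NH][CrO3Cl] (2.5 equiv), Celite, CH2Cl2, 23 °C
Reagents that add atoms: pyridinium chlorochromate [C5H5NH][CrO3Cl], [O-][Cr](=O)(=O)Cl.c1cc[nH+]cc1 (supplies the C6 oxygen)
Why: Babler–Dauben oxidative transposition, in which the chromate ester of the tertiary allylic alcohol undergoes a [3,3] shift to C6 and is oxidised there to the enone; the non-allylic tertiary C11–OH is inert and C7 (now α to the ketone) keeps its configuration under these non-basic conditions.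

**Step 4**
Reactants: 4 (1R,7S,10R)-11-hydroxyguai-4-en-6-one
Product: 5 (1R,6R,7R,10R)-guai-4-ene-6,11-diol (6β-OH)
Conditions: NaBH4, CeCl3·7H2O, MeOH, −78 °C
Reagents that add atoms: none
Why: Luche 1,2-reduction of the enone, with hydride adding to the α face anti to the bulky β-oriented CMe2OH group on C7 (Felkin–Anh), which sets the 6β carbinol that later controls C4.

**Step 5**
Reactants: 6 phloroglucinol
Product: 7 1,3,5-tris(methoxymethoxy)benzene
Conditions: MOMCl (3.6 equiv), i-Pr2NEt (4 equiv), CH2Cl2/DMF, 0 → 23 °C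
Reagents that add atoms: chloromethyl methyl ether, COCCl
Why: Threefold O-alkylation of the phenols (Williamson-type) installs MOM ethers that later direct both metalations and come off under mild acid.

**Step 6**
Reactants: 7 1,3,5-tris(methoxymethoxy)benzene
Product: 9 2-[2,4,6-tris(methoxymethoxy)phenyl]ethan-1-ol, via aryllithium 8 (not isolated)
Conditions: n-BuLi (1.1 equiv), THF, 0 °C; oxirane (3 equiv), CuI (10 mol %), −40 → 23 °C; H2O
Reagents that add atoms: oxirane, C1CO1
Why: Directed ortho-metalation at the C–H flanked by two MOM ethers, followed by copper-catalysed ring opening of oxirane by the aryllithium.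

**Step 7**
Reactants: 9 2-[2,4,6-tris(methoxymethoxy)phenyl]ethan-1-ol
Product: 10 2-[2,4,6-tris(methoxymethoxy)phenyl]acetic acid
Conditions: (n-Pr4N)[RuO4] (10 mol %), N-methylmorpholine N-oxide monohydrate (10 equiv), MeCN, 23 °C
Reagents that add atoms: water, O (second carboxyl oxygen, via the aldehyde hydrate)
Why: Ley–Griffith oxidation run with the N-oxide hydrate, so the intermediate aldehyde is hydrated and oxidised on to the acid without electrophilic halogen that would attack the electron-rich ring.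

**Step 8**
Reactants: 5 (1R,6R,7R,10R)-guai-4-ene-6,11-diol, 10 2-[2,4,6-tris(methoxymethoxy)phenyl]acetic acid
Product: 11 (1R,6R,7R,10R)-11-hydroxyguai-4-en-6-yl 2-[2,4,6-tris(methoxymethoxy)phenyl]acetate
Conditions: DCC (1.5 equiv), DMAP (0.2 equiv), CH2Cl2, 0 → 23 °C
Reagents that add atoms: none
Why: Steglich esterification, selective for the secondary allylic hydroxyl over the tertiary one and proceeding with retention at C6 because only the acyl–oxygen bond is formed.

**Step 9**
Reactants: 11 (1R,6R,7R,10R)-11-hydroxyguai-4-en-6-yl 2-[2,4,6-tris(methoxymethoxy)phenyl]acetate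
Product: 14 2-[(1R,4R,7R,10R)-11-hydroxyguai-5-en-4-yl]-2-[2,4,6-tris(methoxymethoxy)phenyl]acetic acid, via silyl ketene acetal 12 (not isolated), via rearranged silyl ester 13 (not isolated)
Conditions: Me3SiCl (4 equiv), KN(SiMe3)2 (3 equiv), THF, −78 °C; toluene, 80 °C; aq. citric acid, THF, 23 °C
Reagents that add atoms: none
Why: Ireland–Claisen rearrangement, a suprafacial [3,3] shift across C6–C5=C4 in which the new C–C bond forms at C4 on the β face that carried the C6–O bond (H-6 lies in the alkene plane to avoid A(1,3) strain with the C4 methyl, so C6–O is perpendicular), giving the (4R) quaternary centre and the C5=C6 alkene in one event; the benzylic stereocentre is erased in step 10.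

**Step 10**
Reactants: 14 2-[(1R,4R,7R,10R)-11-hydroxyguai-5-en-4-yl]-2-[2,4,6-tris(methoxymethoxy)phenyl]acetic acid
Product: 15 (1R,4R,7R,10R)-4-{[2,4,6-tris(methoxymethoxy)phenyl]methyl}guai-5-en-11-ol
Conditions: 9-mesityl-10-phenylacridinium tetrafluoroborate (5 mol %), PhSSPh (10 mol %), i-Pr2NEt (0.2 equiv), CF3CH2OH, 450 nm LEDs, 23 °C
Reagents that add atoms: none
Why: Photoredox hydrodecarboxylation, in which single-electron oxidation of the arylacetate releases CO2 to give a benzylic radical that is reduced by hydrogen-atom transfer from thiophenol; the radical is benzylic, so cyclisation onto the neighbouring alkene is reversible and unproductive, and C4 is untouched.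

**Step 11**
Reactants: 15 (1R,4R,7R,10R)-4-{[2,4,6-tris(methoxymethoxy)phenyl]methyl}guai-5-en-11-ol, 16 3-methylbutanal
Product: 20 3-{[(1R,4R,7R,10R)-11-hydroxyguai-5-en-4-yl]methyl}-5-(1-hydroxy-3-methylbutyl)-2,4,6-tris(methoxymethoxy)benzaldehyde, via first aryllithium 17 (not isolated), via lithium dialkoxide 18 (not isolated), via second aryllithium 19 (not isolated)
Conditions: n-BuLi (2.2 equiv), TMEDA, THF, 0 °C; 16 (1.05 equiv), −78 °C; n-BuLi (1.5 equiv), 0 °C; DMF (3 equiv), −78 → 0 °C; H2O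
Reagents that add atoms: N,N-dimethylformamide, CN(C)C=O
Why: Two sequential directed ortho-metalations (each remaining aryl C–H lies between two MOM ethers), the first aryllithium adding to the aldehyde and the second being formylated by DMF, with the lithium alkoxides inert to the second lithiation; the new carbinol centre is a mixture that is oxidised away in step 12.

**Step 12**
Reactants: 20 3-{[(1R,4R,7R,10R)-11-hydroxyguai-5-en-4-yl]methyl}-5-(1-hydroxy-3-methylbutyl)-2,4,6-tris(methoxymethoxy)benzaldehyde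
Product: 21 3-{[(1R,4R,7R,10R)-11-hydroxyguai-5-en-4-yl]methyl}-5-(3-methylbutanoyl)-2,4,6-tris(methoxymethoxy)benzaldehyde
Conditions: Dess–Martin periodinane (1.5 equiv), CH2Cl2, 23 °C
Reagents that add atoms: none
Why: Dess–Martin oxidation of the secondary benzylic alcohol to the aryl ketone, conditions under which the aldehyde, the tertiary alcohol and the trisubstituted alkene are inert.

**Step 13**
Reactants: 21 3-{[(1R,4R,7R,10R)-11-hydroxyguai-5-en-4-yl]methyl}-5-(3-methylbutanoyl)-2,4,6-tris(methoxymethoxy)benzaldehyde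
Product: 22 2,4,6-trihydroxy-3-{[(1R,4R,7R,10R)-11-hydroxyguai-5-en-4-yl]methyl}-5-(3-methylbutanoyl)benzaldehyde (CNP0583424.1)
Conditions: HCl (1.25 M in MeOH), 23 °C
Reagents that add atoms: none
Why: Acid-catalysed acetal exchange removes the three MOM ethers (each is ortho to a carbonyl and cleaves readily), and dilute acid at room temperature spares the tertiary alcohol and the hindered alkene; no stereocentre is touched.

**Compound list**
1 | (−)-α-gurjunene, (1aR,4R,4aR,7bS)-1,1,4,7-tetramethyl-1a,2,3,4,4a,5,6,7b-octahydro-1H-cyclopropa[e]azulene | CC1=C2[C@H](CC1)[C@H](C)CC[C@@H]3[C@H]2C3(C)C | starting material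
2 | 4α,5α-epoxy-α-gurjunene (epoxide anti to the cyclopropane) | C[C@@]12CC[C@@H]3[C@H](C)CC[C@@H]4[C@@H](C4(C)C)[C@@]13O2 | intermediate
3 | (1R,4R,7R,10R)-guai-5-ene-4,11-diol (4α-OH) | C[C@@]1(O)CC[C@H]2C1=C[C@H](C(C)(C)O)CC[C@H]2C | intermediate
4 | (1R,7S,10R)-11-hydroxyguai-4-en-6-one | CC1=C2C(=O)[C@H](C(C)(C)O)CC[C@@H](C)[C@H]2CC1 | intermediate
5 | (1R,6R,7R,10R)-guai-4-ene-6,11-diol (6β-OH) | CC1=C2[C@H](O)[C@H](C(C)(C)O)CC[C@@H](C)[C@H]2CC1 | intermediate
6 | phloroglucinol (benzene-1,3,5-triol) | Oc1cc(O)cc(O)c1 | starting material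
7 | 1,3,5-tris(methoxymethoxy)benzene | COCOc1cc(OCOC)cc(OCOC)c1 | intermediate
8 | 2,4,6-tris(methoxymethoxy)phenyllithium | [Li]c1c(OCOC)cc(OCOC)cc1OCOC | intermediate
9 | 2-[2,4,6-tris(methoxymethoxy)phenyl]ethan-1-ol | OCCc1c(OCOC)cc(OCOC)cc1OCOC | intermediate
10 | 2-[2,4,6-tris(methoxymethoxy)phenyl]acetic acid | OC(=O)Cc1c(OCOC)cc(OCOC)cc1OCOC | intermediate
11 | (1R,6R,7R,10R)-11-hydroxyguai-4-en-6-yl 2-[2,4,6-tris(methoxymethoxy)phenyl]acetate | CC1=C2[C@H](OC(=O)Cc3c(OCOC)cc(OCOC)cc3OCOC)[C@H](C(C)(C)O)CC[C@@H](C)[C@H]2CC1 | intermediate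
12 | trimethylsilyl ketene acetal of 11 with C11–O–SiMe3 (ketene acetal geometry not controlled) | CC1=C2[C@H](OC(O[Si](C)(C)C)=Cc3c(OCOC)cc(OCOC)cc3OCOC)[C@H](C(C)(C)O[Si](C)(C)C)CC[C@@H](C)[C@H]2CC1 | intermediate
13 | trimethylsilyl 2-[(1R,4R,7R,10R)-11-(trimethylsilyloxy)guai-5-en-4-yl]-2-[2,4,6-tris(methoxymethoxy)phenyl]acetate | C[Si](C)(C)OC(=O)C(c1c(OCOC)cc(OCOC)cc1OCOC)[C@@]2(C)CC[C@H]3C2=C[C@H](C(C)(C)O[Si](C)(C)C)CC[C@H]3C | intermediate
14 | 2-[(1R,4R,7R,10R)-11-hydroxyguai-5-en-4-yl]-2-[2,4,6-tris(methoxymethoxy)phenyl]acetic acid (benzylic epimers) | OC(=O)C(c1c(OCOC)cc(OCOC)cc1OCOC)[C@@]2(C)CC[C@H]3C2=C[C@H](C(C)(C)O)CC[C@H]3C | intermediate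
15 | (1R,4R,7R,10R)-4-{[2,4,6-tris(methoxymethoxy)phenyl]methyl}guai-5-en-11-ol | COCOc1cc(OCOC)c(C[C@@]2(C)CC[C@H]3C2=C[C@H](C(C)(C)O)CC[C@H]3C)c(OCOC)c1 | intermediate
16 | 3-methylbutanal (isovaleraldehyde) | CC(C)CC=O | starting material
17 | aryllithium of 15 (C3′–Li, C11–OLi) | [Li]c1c(OCOC)cc(OCOC)c(C[C@@]2(C)CC[C@H]3C2=C[C@H](C(C)(C)O[Li])CC[C@H]3C)c1OCOC | intermediate
18 | dilithium dialkoxide after aldehyde addition | CC(C)CC(O[Li])c1c(OCOC)cc(OCOC)c(C[C@@]2(C)CC[C@H]3C2=C[C@H](C(C)(C)O[Li])CC[C@H]3C)c1OCOC | intermediate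
19 | C5′-lithiated dialkoxide | CC(C)CC(O[Li])c1c(OCOC)c([Li])c(OCOC)c(C[C@@]2(C)CC[C@H]3C2=C[C@H](C(C)(C)O[Li])CC[C@H]3C)c1OCOC | intermediate
20 | 3-{[(1R,4R,7R,10R)-11-hydroxyguai-5-en-4-yl]methyl}-5-(1-hydroxy-3-methylbutyl)-2,4,6-tris(methoxymethoxy)benzaldehyde (carbinol epimers) | CC(C)CC(O)c1c(OCOC)c(C=O)c(OCOC)c(C[C@@]2(C)CC[C@H]3C2=C[C@H](C(C)(C)O)CC[C@H]3C)c1OCOC | intermediate
21 | 3-{[(1R,4R,7R,10R)-11-hydroxyguai-5-en-4-yl]methyl}-5-(3-methylbutanoyl)-2,4,6-tris(methoxymethoxy)benzaldehyde | CC(C)CC(=O)c1c(OCOC)c(C=O)c(OCOC)c(C[C@@]2(C)CC[C@H]3C2=C[C@H](C(C)(C)O)CC[C@H]3C)c1OCOC | intermediate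
22 | 2,4,6-trihydroxy-3-{[(1R,4R,7R,10R)-11-hydroxyguai-5-en-4-yl]methyl}-5-(3-methylbutanoyl)benzaldehyde (CNP0583424.1) | CC(C)CC(=O)c1c(O)c(C=O)c(O)c(C[C@@]2(C)CC[C@H]3C2=C[C@H](C(C)(C)O)CC[C@H]3C)c1O | target

**Totals**
Total step count: 13. Longest linear sequence: 10 (steps 1–4 and 8–13, from 1).

**Three steps most likely to fail**

Step 9 (Ireland–Claisen). The new bond joins a fully substituted alkene carbon to a carbon bearing a 2,6-dioxygenated aryl group, so the transition state is very congested. Fallback, setting out from 5 and coming back at 15: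
- The secondary alkoxide of 5 is alkylated with Bu3SnCH2I (KH, 18-crown-6, THF) to give 6β-[(tributylstannyl)methoxy]guai-4-en-11-ol F1.
- n-BuLi (2.2 equiv, THF, −78 °C) effects tin–lithium exchange and a Wittig–Still [2,3] shift with the same suprafacial O-6 → C-4 transfer, giving 4β-(hydroxymethyl)guai-5-en-11-ol F2.
- Dess–Martin oxidation gives 11-hydroxyguai-5-ene-4β-carbaldehyde F3.
- Addition of aryllithium 8 (2.2 equiv) gives (11-hydroxyguai-5-en-4β-yl)[2,4,6-tris(methoxymethoxy)phenyl]methanol F4.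
- 1,1′-Thiocarbonyldiimidazole acylates the secondary hydroxyl selectively to the imidazol-1-ylthiocarbonate F5.
- Bu3SnH/AIBN (toluene, 90 °C, Barton–McCombie deoxygenation) delivers 15.

Step 10 (hydrodecarboxylation). The acid is very hindered, and the trialkoxyarene and the alkene are also oxidisable by the photocatalyst. Fallback, setting out from 14 and coming back at 15: 14 is converted with 2,2′-dithiobis(pyridine N-oxide) and PBu3 (THF, dark) into the 2-thioxopyridin-1(2H)-yl (Barton) ester F6, which is photolysed with t-BuSH in a radical chain decarboxylation to 15.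

Step 4 (facial selectivity of the reduction). A flexible cycloheptenone may give mainly the 6α-alcohol, which would invert C4 after the rearrangement. Fallback, setting out from 4 and coming back at 11: the ketone is reduced with Me4NBH(OAc)3 (MeCN/AcOH, −30 °C), where hydride is delivered intramolecularly from the C11 alkoxyborohydride to the β face, giving (1R,6S,7R,10R)-guai-4-ene-6,11-diol F7. F7 is esterified with 10 under Mitsunobu conditions (PPh3, DIAD, THF), which inverts C6 and gives 11 directly.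

**Further compounds**
F1 | step 9 | 6β-[(tributylstannyl)methoxy]guai-4-en-11-ol | CC1=C2[C@H](OC[Sn](CCCC)(CCCC)CCCC)[C@H](C(C)(C)O)CC[C@@H](C)[C@H]2CC1
F2 | step 9 | 4β-(hydroxymethyl)guai-5-en-11-ol | OC[C@@]1(C)CC[C@H]2C1=C[C@H](C(C)(C)O)CC[C@H]2C
F3 | step 9 | 11-hydroxyguai-5-ene-4β-carbaldehyde | O=C[C@@]1(C)CC[C@H]2C1=C[C@H](C(C)(C)O)CC[C@H]2C
F4 | step 9 | (11-hydroxyguai-5-en-4β-yl)[2,4,6-tris(methoxymethoxy)phenyl]methanol | OC(c1c(OCOC)cc(OCOC)cc1OCOC)[C@@]2(C)CC[C@H]3C2=C[C@H](C(C)(C)O)CC[C@H]3C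
F5 | step 9 | O-(imidazol-1-ylthiocarbonyl) derivative of F4 | S=C(n1ccnc1)OC(c1c(OCOC)cc(OCOC)cc1OCOC)[C@@]2(C)CC[C@H]3C2=C[C@H](C(C)(C)O)CC[C@H]3C
F6 | step 10 | 2-thioxopyridin-1(2H)-yl ester of 14 | S=c1ccccn1OC(=O)C(c1c(OCOC)cc(OCOC)cc1OCOC)[C@@]2(C)CC[C@H]3C2=C[C@H](C(C)(C)O)CC[C@H]3C
F7 | step 4 | (1R,6S,7R,10R)-guai-4-ene-6,11-diol (6α-OH) | CC1=C2[C@@H](O)[C@H](C(C)(C)O)CC[C@@H](C)[C@H]2CC1
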